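Abietane numbering is used throughout: ring B is C5–C10, ring C is C8, C9 and C11–C14, the acid chain is C1–C3, and the isopropenyl carbon on C5 is C4.

## The problem

The target 25 is a 3,4-seco-abietane: a hexasubstituted benzene (ring C) fused to a cyclohexanone (ring B). The quaternary benzylic carbon C10 carries a methyl group and the propanoic acid chain, and the neighbouring C5 carries an isopropenyl group. Ring C bears four different substituents in a fixed order (C11 hydroxyl, C12 methoxy, C13 isopropyl, C14 hydroxyl), so its positions cannot be told apart by classical aromatic substitution. The two stereocentres are contiguous. C10 cannot be corrected once made, but a C5 isopropenyl group can steer a reagent to the opposite face of C10, so one catalyst-controlled event at C5 can set both. The fragile groups are the electron-rich hydroquinone (air oxidation to the quinone, fastest under base), the isopropenyl group (protonated by strong acid, a competitor in any allylic or electrophilic oxidation) and the free acid. The C7 ketone must not be present while C9 is a carbanion. The enabling feature is that ring C is a 2-methoxy-3-alkylhydroquinone whose remaining two carbons, C8 and C9, can be an alkene of ring B. That is exactly what a squarate-derived 4-alkenyl-4-hydroxycyclobutenone turns into on heating, with C11 as the carbinol carbon, C12=C13 as the ring alkene and C14 as the ketone carbon.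

## Retrosynthesis

**25 back to 22 (no skeletal bond cut).** The hydroquinone, the C7 ketone and the acid are traced to quinone keto acid 24 by a mild two-electron reduction. 24 is traced to tetraol 23 by one hexavalent chromium oxidation that raises three sites at once, and 23 to the bis-silyl ether 22. C3 is carried as a protected alcohol rather than an ester because the C9 carbanion needed earlier sits five atoms from C3 and would close a five-membered ketone onto any ester (a Parham-type cyclisation). C7 is carried as a silyl ether because a C7 ketone would make C8=C9 an enone. The price is one oxidation step that passes through the quinone.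

**22 back to 19 (cut C8–C14; ring C opened).** The retro-Moore cut replaces the arene by a cyclohexene and a four-membered ring. Against stepwise decoration of a preformed arene, it fixes the order OH/OMe/i-Pr/OH by connectivity. Against intermolecular annulations, it needs no reagent and is unimolecular. The forward reaction must open the cyclobutenone with the hydroxyl turning outward and close onto C8 beside the quaternary C10 without disturbing two silyl ethers and the isopropenyl group.

**19 back to 13 and 17 (cut C9–C11).** Alkenyllithium 18, from iodide 13, adds to the ketone-like carbonyl of dione 17. This is the most convergent cut and forms the bond next to the quaternary centre by 1,2-addition of a small sp2 carbanion, which is much less sensitive to crowding than a conjugate addition at C9 would be. It asks for fast halogen–lithium exchange, no internal electrophile in 13, and attack at the carbonyl flanked by the methoxy-bearing carbon.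

**17 back to 14 and 15 (cut C13–C15).** Dimethyl squarate 14 takes up the isopropyl group from 15 at one of its two equivalent carbonyls, and acid then expels methanol from adduct 16. The symmetry of 14 removes any regiochemical question.

**13 back to 9 (C9–I from C9=O; C3 alcohol from the ester).** Iodide 13 comes from diol 12 and this from hydroxy ester 11, whose C9–I bond derives from the ketone of 9 through hydrazone 10. C10 is quaternary, so only C8 can lose a proton and the alkene position is fixed. The ester is reduced after the hydrazine step (a tert-butyl ester resists hydrazine) and before metalation.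

**9 back to 5 (cut C7–O).** The C7 oxygen is introduced by conjugate borylation/oxidation of enone 7 (through boronate 8), and 7 by dehydrogenation of ketone 5 through silyl enol ether 6. A later allylic oxidation would compete with the isopropenyl group, whereas the enone route addresses C7 alone. The C7 configuration is irrelevant.

**5 back to 1, 2 and 3 (cut C4–C5 and C10–C1).** Asymmetric conjugate addition of isopropenylmagnesium bromide 2 to 2-methylcyclohex-2-en-1-one 1 (CuBr·SMe2 with a chiral ferrocenyl diphosphine) sets C5. The regiodefined magnesium enolate 4 is trapped by tert-butyl acrylate 3 at C10 anti to the isopropenyl group. Three simple commercial compounds give both stereocentres in one flask.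

## Roads not taken

**Alternative 1:** The cut is C4–C5 and C10–C1 as the central event: 1, 2 and 3 are joined by copper-catalysed asymmetric conjugate addition and enolate trapping to give keto ester A1, which is identical with 5.
- Merits: it solves the whole stereochemical problem catalytically in one operation from commodity chemicals.
- Weak points: as a strategy it ends at ring B. Ring C, the C7 oxygen and the ordered arene substituents, which are the hard part of 25, are left open.
- Comparison: in stereocontrol it is exactly as good as the chosen plan, because the chosen plan uses it as step 1. What the chosen plan adds is a defined, regiochemically programmed way from A1 to the arene.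

**Alternative 2:** The cut is C5–C10 and C6–C7, opening ring B. Irradiation of the ortho-formyl aryl lactone A2 would give a hydroxy-ortho-quinodimethane that adds endo to the dienoate A3 to give cycloadduct A4.
- Merits: it is convergent and forms two C–C bonds, ring B and the quaternary centre in one step on an arene that already has the right substituents. In bond construction per step it is better than the chosen key step, which forms one bond and no stereocentre.
- Weak points:
  - The diene terminus C10 is fully substituted and held in a seven-membered lactone, so photoenolisation from a tertiary benzylic C–H and cycloaddition at a tetrasubstituted terminus must outrun re-ketonisation.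
  - A3 offers two alkenes and can itself act as a diene.
  - The step is racemic unless a chiral mediator can be found for this substrate.
  - A4 carries surplus functionality: the C6 ester must be excised after C7 oxidation, the C14 methyl ether cleaved in the presence of the C12 one, and the lactone opened.
  - The pentasubstituted arene A2 needs its own multistep synthesis, in which the order of ring C substituents must be established by aromatic chemistry.
- Comparison: if the photocycloaddition worked and could be made enantioselective, this road would be more convergent. The chosen plan sets against it catalyst-controlled absolute configuration and an arene whose constitution is fixed by construction.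

**Alternative 3:** The cut is C9–C11 and C8–C14, both bonds between rings B and C. The anion of sulfonyl butenolide A5 would add to C9 of enone A6, the C8 enolate would acylate the lactone carbonyl, and loss of sulfinate and aromatisation would give methyl ester A7, one hydrolysis from 25.
- Merits: it is the most convergent option, and the annulation delivers C7, C11 and C14 at their final oxidation levels with no protecting groups on ring C. In redox economy and endgame length it is better than the chosen plan.
- Weak points:
  - The Michael addition must occur at C9, a β-carbon attached directly to quaternary C10, with a bulky sulfonyl-stabilised anion. This is the least favourable acceptor type for such annulations.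
  - A5 is a monocyclic tetronate-type donor with a vinylogously acidic isopropyl methine and a displaceable methoxy group, rather than the usual benzo-fused donor.
  - A6 requires the ring B chemistry of the chosen plan plus a carbonyl transposition.
  - The final ester hydrolysis exposes the hydroquinone to base.
- Comparison: the chosen plan forms the same two bonds in separate, easier events: a 1,2-addition at −78 °C that is indifferent to C10, and an intramolecular electrocyclisation. It pays for this with three extra protecting-group and redox steps.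

Key step: step 9

Assumption: the sense of induction of the CuBr·SMe2/ferrocenyl diphosphine catalyst with an alkenyl Grignard reagent on this α-methyl enone is not predicted here; the ligand in step 1 is used as whichever antipode delivers (S)-C5, both antipodes being available.

Assumption: C7 is drawn as the expected major epimer (oxygen trans to the isopropenyl group) and the C11 carbinol of 19 as a mixture; both centres become sp2, so every epimer converges on 25.

## Route

Step 1
Reactants: 1 2-methylcyclohex-2-en-1-one; 2 isopropenylmagnesium bromide; 3 tert-butyl acrylate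
Product: 5 tert-butyl 3-[(1S,6S)-1-methyl-2-oxo-6-(prop-1-en-2-yl)cyclohexyl]propanoate, via magnesium enolate 4 (not isolated)
Conditions: CuBr·SMe2 (5 mol %), 1-[2-(diphenylphosphino)ferrocenyl]ethyldicyclohexylphosphine (Josiphos, 6 mol %, enantiomer chosen for the configuration of 5), t-BuOMe, −78 °C; then 3, −78 → 0 °C; aq. NH4Cl
Reagents that add atoms: none
Why: Copper-catalysed asymmetric conjugate addition of the Grignard reagent sets C5 under ligand control; the regiodefined magnesium enolate 4 then undergoes Michael addition to the acrylate through C10 on the face anti to the neighbouring isopropenyl group (held pseudoaxial by allylic strain with the enolate methyl), which sets C10 with methyl cis to isopropenyl as in 25.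

Step 2
Reactants: 5 tert-butyl 3-[(1S,6S)-1-methyl-2-oxo-6-(prop-1-en-2-yl)cyclohexyl]propanoate
Product: 7 tert-butyl 3-[(1S,6S)-1-methyl-2-oxo-6-(prop-1-en-2-yl)cyclohex-3-en-1-yl]propanoate, via trimethylsilyl enol ether 6 (not isolated)
Conditions: LiN(i-Pr)2 (1.05 equiv), Me3SiCl, THF, −78 °C; concentrate; then Pd(OAc)2 (1.05 equiv), MeCN, rt
Reagents that add atoms: chlorotrimethylsilane, C[Si](C)(C)Cl (silyl group of intermediate 6 only)
Why: Saegusa–Ito dehydrogenation; C10 is quaternary, so the ketone can enolise only towards C8 and the C7=C8 enone is the only possible product, while the less acidic ester α-position is left alone by one equivalent of amide base with internal silyl quench.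

Step 3
Reactants: 7 tert-butyl 3-[(1S,6S)-1-methyl-2-oxo-6-(prop-1-en-2-yl)cyclohex-3-en-1-yl]propanoate
Product: 9 tert-butyl 3-[(1S,4R,6S)-4-hydroxy-1-methyl-2-oxo-6-(prop-1-en-2-yl)cyclohexyl]propanoate, via β-boryl ketone 8 (not isolated)
Conditions: B2pin2 (1.1 equiv), CuCl (5 mol %), bis[2-(diphenylphosphino)phenyl] ether (5 mol %), NaOt-Bu (10 mol %), MeOH (2 equiv), THF, rt; then NaBO3·4H2O, THF/H2O, rt
Reagents that add atoms: bis(pinacolato)diboron, CC1(C)OB(OC1(C)C)B1OC(C)(C)C(C)(C)O1 (boryl group of intermediate 8 only); sodium perborate tetrahydrate, [Na+].[Na+].O[B-]1(O)OO[B-](O)(O)OO1.O.O.O.O.O.O (oxygen at C7 of 9)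
Why: Copper-catalysed conjugate borylation of a cyclic enone followed by perborate oxidation of the C–B bond with retention; boron should enter C7 anti to the C5 substituent (the usual trans-3,5 outcome for 5-substituted cyclohexenones), the unactivated isopropenyl alkene does not react, and the C7 configuration is of no consequence.

Step 4
Reactants: 9 tert-butyl 3-[(1S,4R,6S)-4-hydroxy-1-methyl-2-oxo-6-(prop-1-en-2-yl)cyclohexyl]propanoate
Product: 11 tert-butyl 3-[(1S,4R,6S)-4-hydroxy-2-iodo-1-methyl-6-(prop-1-en-2-yl)cyclohex-2-en-1-yl]propanoate, via hydrazone 10 (not isolated)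
Conditions: N2H4·H2O, AcOH (cat.), EtOH, rt → 40 °C; concentrate; then I2, 1,1,3,3-tetramethylguanidine, THF, 0 °C → rt
Reagents that add atoms: hydrazine hydrate, NN.O (nitrogen atoms of intermediate 10 only); iodine, II (iodine at C9 of 11)
Why: Barton vinyl iodide synthesis; iodine oxidises the hydrazone to an α-iodo cation that loses nitrogen and the only available β-proton (C8–H), a sequence that is reliable for ketones flanked by a quaternary carbon; acid-buffered condensation disfavours base-induced loss of the β-hydroxyl and the tert-butyl ester resists hydrazine.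

Step 5
Reactants: 11 tert-butyl 3-[(1S,4R,6S)-4-hydroxy-2-iodo-1-methyl-6-(prop-1-en-2-yl)cyclohex-2-en-1-yl]propanoate
Product: 12 (1R,4S,5S)-4-(3-hydroxypropyl)-3-iodo-4-methyl-5-(prop-1-en-2-yl)cyclohex-2-en-1-ol
Conditions: i-Bu2AlH (4 equiv), CH2Cl2, −78 → 0 °C; aq. potassium sodium tartrate
Reagents that add atoms: none
Why: Hydride reduction of the ester to the primary alcohol; the alkenyl iodide and both alkenes are inert to the aluminium hydride at this temperature, and the only electrophile that could intercept the C9 carbanion of step 8 is removed.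

Step 6
Reactants: 12 (1R,4S,5S)-4-(3-hydroxypropyl)-3-iodo-4-methyl-5-(prop-1-en-2-yl)cyclohex-2-en-1-ol
Product: 13 (1R,4S,5S)-1-(tert-butyldimethylsilyloxy)-4-[3-(tert-butyldimethylsilyloxy)propyl]-3-iodo-4-methyl-5-(prop-1-en-2-yl)cyclohex-2-ene
Conditions: t-BuMe2SiCl (2.5 equiv), imidazole, DMF, rt
Reagents that add atoms: tert-butyldimethylsilyl chloride, CC(C)(C)[Si](C)(C)Cl
Why: Standard silyl ether formation on a primary and a secondary allylic alcohol; the two ethers survive organolithium reagents and 110 °C and fall together to fluoride in step 10.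

Step 7
Reactants: 14 dimethyl squarate; 15 isopropylmagnesium chloride
Product: 17 3-methoxy-4-(propan-2-yl)cyclobut-3-ene-1,2-dione, via hydroxycyclobutenone adduct 16 (not isolated)
Conditions: THF, −78 °C; aq. NH4Cl; then conc. HCl (cat.), CH2Cl2, rt
Reagents that add atoms: none
Why: 1,2-Addition of the Grignard reagent to one of the two equivalent carbonyls of the squaric ester, then acid-catalysed 1,3-transposition of the hydroxyl and loss of methanol from the resulting hemiketal, the standard route to 3-alkyl-4-alkoxycyclobutenediones.

Step 8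
Reactants: 13 (1R,4S,5S)-1-(tert-butyldimethylsilyloxy)-4-[3-(tert-butyldimethylsilyloxy)propyl]-3-iodo-4-methyl-5-(prop-1-en-2-yl)cyclohex-2-ene; 17 3-methoxy-4-(propan-2-yl)cyclobut-3-ene-1,2-dione
Product: 19 4-[(3R,5S,6S)-3-(tert-butyldimethylsilyloxy)-6-[3-(tert-butyldimethylsilyloxy)propyl]-6-methyl-5-(prop-1-en-2-yl)cyclohex-1-en-1-yl]-4-hydroxy-3-methoxy-2-(propan-2-yl)cyclobut-2-en-1-one (both carbinol epimers), via alkenyllithium 18 (not isolated)
Conditions: t-BuLi (2.1 equiv), Et2O, −78 °C; then 17, THF, −78 °C; aq. NH4Cl at −78 °C
Reagents that add atoms: tert-butyllithium, [Li]C(C)(C)C (lithium of intermediate 18 only)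
Why: Iodine–lithium exchange followed by 1,2-addition of the alkenyllithium to a cyclobutenedione; the carbonyl flanked by the methoxy-bearing carbon is the more electrophilic (the other is a vinylogous ester and is shielded by the isopropyl group), so C11 ends next to C12–OMe and the remaining ketone next to C13; the new carbinol centre is formed without control and is destroyed in step 9.

Step 9
Reactants: 19 4-[(3R,5S,6S)-3-(tert-butyldimethylsilyloxy)-6-[3-(tert-butyldimethylsilyloxy)propyl]-6-methyl-5-(prop-1-en-2-yl)cyclohex-1-en-1-yl]-4-hydroxy-3-methoxy-2-(propan-2-yl)cyclobut-2-en-1-one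
Product: 22 (5S,6S,8R)-8-(tert-butyldimethylsilyloxy)-5-[3-(tert-butyldimethylsilyloxy)propyl]-3-methoxy-5-methyl-2-(propan-2-yl)-6-(prop-1-en-2-yl)-5,6,7,8-tetrahydronaphthalene-1,4-diol, via dienylketene 20 (not isolated), via cyclohexadienone 21 (not isolated)
Conditions: toluene (degassed), 110 °C, argon
Reagents that add atoms: none
Why: Heating opens the cyclobutenone by conrotatory 4π-electrocyclic cleavage of the C11–C14 bond, the C11 hydroxyl rotating outward so that the C9 alkenyl group turns inward and the (Z)-dienylketene 20 results. The ketene carbon C14 then bonds to C8 in a thermal disrotatory 6π-electrocyclisation, which closes ring C as a six-membered carbocycle (cyclohexadienone 21), and enolisation of the C8–H gives the aromatic 11,14-hydroquinone 22. This is the Moore rearrangement of squarate-derived 4-alkenyl-4-hydroxycyclobutenones, a known benzannulation that needs no reagent. No stereocentre is created: the carbinol centre of 19 and the transient sp3 C8 of 21 both end as arene carbons, and C5, C7 and C10 are spectators. The selectivity required is constitutional and torquoselective: the order OH/OMe/i-Pr/OH around ring C is fixed by the connectivity of 19, and the outward preference of the donor hydroxyl secures the inward alkenyl group that closure needs. Release of four-membered ring strain and aromatisation drive the sequence, and the silyl ethers and the isopropenyl group are inert under these neutral conditions.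

Step 10
Reactants: 22 (5S,6S,8R)-8-(tert-butyldimethylsilyloxy)-5-[3-(tert-butyldimethylsilyloxy)propyl]-3-methoxy-5-methyl-2-(propan-2-yl)-6-(prop-1-en-2-yl)-5,6,7,8-tetrahydronaphthalene-1,4-diol
Product: 23 (5R,7S,8S)-8-(3-hydroxypropyl)-2-methoxy-8-methyl-3-(propan-2-yl)-7-(prop-1-en-2-yl)-5,6,7,8-tetrahydronaphthalene-1,4,5-triol
Conditions: n-Bu4NF (3 equiv), AcOH (3 equiv), THF, 0 °C → rt, argon
Reagents that add atoms: none
Why: Fluoride desilylation of both silyl ethers; the acetic acid buffer keeps the hydroquinone protonated and so slows its air oxidation, and any quinone that does form is the same intermediate that step 11 passes through.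

Step 11
Reactants: 23 (5R,7S,8S)-8-(3-hydroxypropyl)-2-methoxy-8-methyl-3-(propan-2-yl)-7-(prop-1-en-2-yl)-5,6,7,8-tetrahydronaphthalene-1,4,5-triol
Product: 24 3-[(1S,2S)-7-methoxy-1-methyl-4,5,8-trioxo-6-(propan-2-yl)-2-(prop-1-en-2-yl)-1,2,3,4,5,8-hexahydronaphthalen-1-yl]propanoic acid
Conditions: CrO3, H2SO4, H2O, acetone, 0 °C; then i-PrOH
Reagents that add atoms: water, O (second oxygen of the C3 carboxyl group)
Why: Jones oxidation; hexavalent chromium takes the hydroquinone to the quinone (which then shields ring C), the secondary C7 carbinol to the ketone and the primary alcohol through its aldehyde hydrate to the acid in one operation, and isolated isopropenyl groups ordinarily survive these conditions, as in the oxidation of isopropenyl-bearing triterpenoid diols to keto acids.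

Step 12
Reactants: 24 3-[(1S,2S)-7-methoxy-1-methyl-4,5,8-trioxo-6-(propan-2-yl)-2-(prop-1-en-2-yl)-1,2,3,4,5,8-hexahydronaphthalen-1-yl]propanoic acid
Product: 25 3-[(1S,2S)-5,8-dihydroxy-7-methoxy-1-methyl-4-oxo-6-(propan-2-yl)-2-(prop-1-en-2-yl)-1,2,3,4-tetrahydronaphthalen-1-yl]propanoic acid
Conditions: Na2S2O4, EtOAc/H2O, rt, argon
Reagents that add atoms: none
Why: Two-electron reduction of a quinone to its hydroquinone by dithionite; the aryl ketone, the alkene and the acid are untouched, and the product is stabilised by the hydrogen bond between the C14 hydroxyl and the C7 carbonyl.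

## Compound list

1 | 2-methylcyclohex-2-en-1-one | CC1=CCCCC1=O | starting material
2 | isopropenylmagnesium bromide | C=C(C)[Mg]Br | starting material
3 | tert-butyl acrylate | C=CC(=O)OC(C)(C)C | starting material
4 | bromo[(3S)-2-methyl-3-(prop-1-en-2-yl)cyclohex-1-en-1-olato]magnesium (magnesium enolate) | C=C(C)[C@@H]1CCCC(O[Mg]Br)=C1C | intermediate
5 | tert-butyl 3-[(1S,6S)-1-methyl-2-oxo-6-(prop-1-en-2-yl)cyclohexyl]propanoate | C=C(C)[C@@H]1CCCC(=O)[C@@]1(C)CCC(=O)OC(C)(C)C | intermediate
6 | tert-butyl 3-[(1S,6S)-1-methyl-6-(prop-1-en-2-yl)-2-(trimethylsilyloxy)cyclohex-2-en-1-yl]propanoate | C=C(C)[C@@H]1CCC=C(O[Si](C)(C)C)[C@@]1(C)CCC(=O)OC(C)(C)C | intermediate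
7 | tert-butyl 3-[(1S,6S)-1-methyl-2-oxo-6-(prop-1-en-2-yl)cyclohex-3-en-1-yl]propanoate | C=C(C)[C@@H]1CC=CC(=O)[C@@]1(C)CCC(=O)OC(C)(C)C | intermediate
8 | tert-butyl 3-[(1S,4R,6S)-1-methyl-2-oxo-6-(prop-1-en-2-yl)-4-(4,4,5,5-tetramethyl-1,3,2-dioxaborolan-2-yl)cyclohexyl]propanoate | C=C(C)[C@@H]1C[C@@H](B2OC(C)(C)C(C)(C)O2)CC(=O)[C@@]1(C)CCC(=O)OC(C)(C)C | intermediate
9 | tert-butyl 3-[(1S,4R,6S)-4-hydroxy-1-methyl-2-oxo-6-(prop-1-en-2-yl)cyclohexyl]propanoate | C=C(C)[C@@H]1C[C@@H](O)CC(=O)[C@@]1(C)CCC(=O)OC(C)(C)C | intermediate
10 | tert-butyl 3-[(1S,4R,6S)-2-hydrazinylidene-4-hydroxy-1-methyl-6-(prop-1-en-2-yl)cyclohexyl]propanoate | C=C(C)[C@@H]1C[C@@H](O)CC(=NN)[C@@]1(C)CCC(=O)OC(C)(C)C | intermediate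
11 | tert-butyl 3-[(1S,4R,6S)-4-hydroxy-2-iodo-1-methyl-6-(prop-1-en-2-yl)cyclohex-2-en-1-yl]propanoate | C=C(C)[C@@H]1C[C@@H](O)C=C(I)[C@@]1(C)CCC(=O)OC(C)(C)C | intermediate
12 | (1R,4S,5S)-4-(3-hydroxypropyl)-3-iodo-4-methyl-5-(prop-1-en-2-yl)cyclohex-2-en-1-ol | C=C(C)[C@@H]1C[C@@H](O)C=C(I)[C@@]1(C)CCCO | intermediate
13 | (1R,4S,5S)-1-(tert-butyldimethylsilyloxy)-4-[3-(tert-butyldimethylsilyloxy)propyl]-3-iodo-4-methyl-5-(prop-1-en-2-yl)cyclohex-2-ene | C=C(C)[C@@H]1C[C@@H](O[Si](C)(C)C(C)(C)C)C=C(I)[C@@]1(C)CCCO[Si](C)(C)C(C)(C)C | intermediate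
14 | dimethyl squarate (3,4-dimethoxycyclobut-3-ene-1,2-dione) | COC1=C(OC)C(=O)C1=O | starting material
15 | isopropylmagnesium chloride | CC(C)[Mg]Cl | starting material
16 | 4-hydroxy-2,3-dimethoxy-4-(propan-2-yl)cyclobut-2-en-1-one (racemic) | COC1=C(OC)C(O)(C(C)C)C1=O | intermediate
17 | 3-methoxy-4-(propan-2-yl)cyclobut-3-ene-1,2-dione | COC1=C(C(C)C)C(=O)C1=O | intermediate
18 | alkenyllithium: 13 with lithium in place of iodine at C9, all three stereocentres unchanged | C=C(C)[C@@H]1C[C@@H](O[Si](C)(C)C(C)(C)C)C=C([Li])[C@@]1(C)CCCO[Si](C)(C)C(C)(C)C | intermediate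
19 | 4-[(3R,5S,6S)-3-(tert-butyldimethylsilyloxy)-6-[3-(tert-butyldimethylsilyloxy)propyl]-6-methyl-5-(prop-1-en-2-yl)cyclohex-1-en-1-yl]-4-hydroxy-3-methoxy-2-(propan-2-yl)cyclobut-2-en-1-one (both carbinol epimers) | C=C(C)[C@@H]1C[C@@H](O[Si](C)(C)C(C)(C)C)C=C(C2(O)C(OC)=C(C(C)C)C2=O)[C@@]1(C)CCCO[Si](C)(C)C(C)(C)C | intermediate
20 | (Z)-dienylketene from ring opening of 19: C9–C11(OH)=C12(OMe)–C13(i-Pr)=C14=O, C9 cis to C13 | C=C(C)[C@@H]1C[C@@H](O[Si](C)(C)C(C)(C)C)C=C(/C(O)=C(OC)\C(C(C)C)=C=O)[C@@]1(C)CCCO[Si](C)(C)C(C)(C)C | intermediate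
21 | cyclohexa-2,4-dienone from 20: ring C closed by the C8–C14 bond, C14 ketone, C8 still sp3 (CH) | C=C(C)[C@@H]1C[C@@H](O[Si](C)(C)C(C)(C)C)C2C(=O)C(C(C)C)=C(OC)C(O)=C2[C@@]1(C)CCCO[Si](C)(C)C(C)(C)C | intermediate
22 | (5S,6S,8R)-8-(tert-butyldimethylsilyloxy)-5-[3-(tert-butyldimethylsilyloxy)propyl]-3-methoxy-5-methyl-2-(propan-2-yl)-6-(prop-1-en-2-yl)-5,6,7,8-tetrahydronaphthalene-1,4-diol | C=C(C)[C@@H]1C[C@@H](O[Si](C)(C)C(C)(C)C)c2c(O)c(C(C)C)c(OC)c(O)c2[C@@]1(C)CCCO[Si](C)(C)C(C)(C)C | intermediate
23 | (5R,7S,8S)-8-(3-hydroxypropyl)-2-methoxy-8-methyl-3-(propan-2-yl)-7-(prop-1-en-2-yl)-5,6,7,8-tetrahydronaphthalene-1,4,5-triol | C=C(C)[C@@H]1C[C@@H](O)c2c(O)c(C(C)C)c(OC)c(O)c2[C@@]1(C)CCCO | intermediate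
24 | 3-[(1S,2S)-7-methoxy-1-methyl-4,5,8-trioxo-6-(propan-2-yl)-2-(prop-1-en-2-yl)-1,2,3,4,5,8-hexahydronaphthalen-1-yl]propanoic acid | C=C(C)[C@@H]1CC(=O)C2=C(C(=O)C(OC)=C(C(C)C)C2=O)[C@@]1(C)CCC(=O)O | intermediate
25 | 3-[(1S,2S)-5,8-dihydroxy-7-methoxy-1-methyl-4-oxo-6-(propan-2-yl)-2-(prop-1-en-2-yl)-1,2,3,4-tetrahydronaphthalen-1-yl]propanoic acid | C=C(C)[C@@H]1CC(=O)c2c(O)c(C(C)C)c(OC)c(O)c2[C@@]1(C)CCC(=O)O | target

## Step count and least certain steps

Total: 12 steps. Longest linear sequence: 11 steps (steps 1–6 and 8–12); step 7 makes dione 17 in one step from 14 and 15.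

**Step 9 (key step).** The 6π-closure onto C8 may be slowed by the quaternary C10 beside C9, which gives the ketene time to be captured by the C11 hydroxyl (lactonisation after inward rotation) or to decompose. The free hydroquinone may also oxidise during isolation. The fallback sets out from 13 and 17 and comes back at 23. Step 8 is run as before, but the lithium alkoxide is quenched with Me3SiCl instead of NH4Cl to give the carbinol trimethylsilyl ether F1. With no free hydroxyl the ketene cannot be trapped, and heating F1 in toluene or xylene should give the C11 trimethylsilyl ether of the hydroquinone F2. Treatment with n-Bu4NF/AcOH as in step 10 then removes all three silyl groups and gives 23.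

**Step 1.** Enantioselectivity with an alkenyl Grignard reagent on an α-substituted enone may be insufficient. The ester enolate formed after the Michael addition may also start anionic oligomerisation of the acrylate, or be relayed to C8 and add a second acrylate. The fallback sets out from 1 and 2 and comes back at 5. The copper step is quenched with aq. NH4Cl to give (2S,3R)-2-methyl-3-(prop-1-en-2-yl)cyclohexan-1-one F3, and condensation with benzylamine gives the N-benzyl imine F4. Its secondary enamine tautomer adds to 3 in THF at 40–60 °C at the more substituted α-carbon and anti to the isopropenyl group; this is the known imine/secondary-enamine Michael addition of 2-alkylcyclohexanones, which runs under neutral conditions without an ester enolate. Hydrolysis of the adduct imine F5 with aq. AcOH gives 5.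

**Step 4.** The β-hydroxyl at C7 may be lost by base-induced elimination before the hindered ketone has condensed with hydrazine, or azine formation may compete. The fallback sets out from 9 and comes back at 19.
- Silylation (t-BuMe2SiCl, imidazole) gives the silyl ether F6.
- KN(SiMe3)2 and N-phenylbis(trifluoromethanesulfonimide) at −78 °C give the enol triflate F7.
- i-Bu2AlH reduces the ester to give the hydroxypropyl triflate F8, and a second silylation gives the bis-silyl triflate F9.
- Pd(PPh3)4, Me3SnSnMe3 and LiCl in THF convert F9 into the alkenylstannane F10.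
- Tin–lithium exchange with MeLi gives 18, which adds to 17 as in step 8 to give 19.

**Step 8.** The hindered alkenyllithium may act as a base towards the vinylogously acidic isopropyl methine of 17, or attack the vinylogous ester carbonyl with loss of methoxide, instead of adding to the ketone-like carbonyl. The fallback sets out from 13 and comes back at 19. 18 is generated as before and transmetalated with anhydrous CeCl3 at −78 °C to the alkenylcerium dichloride F11. This less basic, more oxophilic reagent should add to the same carbonyl of 17 and give 19 after aqueous work-up.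

**Step 11.** Aqueous acid may hydrate or cyclise the isopropenyl group, and the enolisable acylquinone may be over-oxidised by chromium. The fallback sets out from 23 and comes back at 24. Dess–Martin periodinane in CH2Cl2 with NaHCO3 should oxidise the hydroquinone, the C7 carbinol and the primary alcohol to the quinone keto aldehyde F12. Buffered NaClO2 (NaH2PO4, 2-methyl-2-butene, t-BuOH/H2O) then takes the aldehyde to the acid 24 without strong acid or chromium.

## Further compounds

F1 | step 9 | 4-[(3R,5S,6S)-3-(tert-butyldimethylsilyloxy)-6-[3-(tert-butyldimethylsilyloxy)propyl]-6-methyl-5-(prop-1-en-2-yl)cyclohex-1-en-1-yl]-3-methoxy-2-(propan-2-yl)-4-(trimethylsilyloxy)cyclobut-2-en-1-one (carbinol trimethylsilyl ether) | C=C(C)[C@@H]1C[C@@H](O[Si](C)(C)C(C)(C)C)C=C(C2(O[Si](C)(C)C)C(OC)=C(C(C)C)C2=O)[C@@]1(C)CCCO[Si](C)(C)C(C)(C)C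
F2 | step 9 | (5S,6S,8R)-8-(tert-butyldimethylsilyloxy)-5-[3-(tert-butyldimethylsilyloxy)propyl]-3-methoxy-5-methyl-2-(propan-2-yl)-6-(prop-1-en-2-yl)-4-(trimethylsilyloxy)-5,6,7,8-tetrahydronaphthalen-1-ol (C11 trimethylsilyl ether of the hydroquinone) | C=C(C)[C@@H]1C[C@@H](O[Si](C)(C)C(C)(C)C)c2c(O)c(C(C)C)c(OC)c(O[Si](C)(C)C)c2[C@@]1(C)CCCO[Si](C)(C)C(C)(C)C
F3 | step 1 | (2S,3R)-2-methyl-3-(prop-1-en-2-yl)cyclohexan-1-one | C=C(C)[C@@H]1CCCC(=O)[C@H]1C
F4 | step 1 | (2S,3R)-N-benzyl-2-methyl-3-(prop-1-en-2-yl)cyclohexan-1-imine (N-benzyl imine) | C=C(C)[C@@H]1CCCC(=NCc2ccccc2)[C@H]1C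
F5 | step 1 | tert-butyl 3-[(1S,6S)-2-(benzylimino)-1-methyl-6-(prop-1-en-2-yl)cyclohexyl]propanoate (adduct imine) | C=C(C)[C@@H]1CCCC(=NCc2ccccc2)[C@@]1(C)CCC(=O)OC(C)(C)C
F6 | step 4 | tert-butyl 3-[(1S,4R,6S)-4-(tert-butyldimethylsilyloxy)-1-methyl-2-oxo-6-(prop-1-en-2-yl)cyclohexyl]propanoate (silyl ether) | C=C(C)[C@@H]1C[C@@H](O[Si](C)(C)C(C)(C)C)CC(=O)[C@@]1(C)CCC(=O)OC(C)(C)C
F7 | step 4 | tert-butyl 3-[(1S,4R,6S)-4-(tert-butyldimethylsilyloxy)-1-methyl-6-(prop-1-en-2-yl)-2-(trifluoromethanesulfonyloxy)cyclohex-2-en-1-yl]propanoate (enol triflate) | C=C(C)[C@@H]1C[C@@H](O[Si](C)(C)C(C)(C)C)C=C(OS(=O)(=O)C(F)(F)F)[C@@]1(C)CCC(=O)OC(C)(C)C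
F8 | step 4 | (3R,5S,6S)-3-(tert-butyldimethylsilyloxy)-6-(3-hydroxypropyl)-6-methyl-5-(prop-1-en-2-yl)cyclohex-1-en-1-yl trifluoromethanesulfonate (hydroxypropyl triflate) | C=C(C)[C@@H]1C[C@@H](O[Si](C)(C)C(C)(C)C)C=C(OS(=O)(=O)C(F)(F)F)[C@@]1(C)CCCO
F9 | step 4 | (3R,5S,6S)-3-(tert-butyldimethylsilyloxy)-6-[3-(tert-butyldimethylsilyloxy)propyl]-6-methyl-5-(prop-1-en-2-yl)cyclohex-1-en-1-yl trifluoromethanesulfonate (bis-silyl triflate) | C=C(C)[C@@H]1C[C@@H](O[Si](C)(C)C(C)(C)C)C=C(OS(=O)(=O)C(F)(F)F)[C@@]1(C)CCCO[Si](C)(C)C(C)(C)C
F10 | step 4 | [(3R,5S,6S)-3-(tert-butyldimethylsilyloxy)-6-[3-(tert-butyldimethylsilyloxy)propyl]-6-methyl-5-(prop-1-en-2-yl)cyclohex-1-en-1-yl]trimethylstannane (alkenylstannane) | C=C(C)[C@@H]1C[C@@H](O[Si](C)(C)C(C)(C)C)C=C([Sn](C)(C)C)[C@@]1(C)CCCO[Si](C)(C)C(C)(C)C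
F11 | step 8 | alkenylcerium dichloride: 18 with CeCl2 in place of lithium at C9 | C=C(C)[C@@H]1C[C@@H](O[Si](C)(C)C(C)(C)C)C=C([Ce](Cl)Cl)[C@@]1(C)CCCO[Si](C)(C)C(C)(C)C
F12 | step 11 | 3-[(1S,2S)-7-methoxy-1-methyl-4,5,8-trioxo-6-(propan-2-yl)-2-(prop-1-en-2-yl)-1,2,3,4,5,8-hexahydronaphthalen-1-yl]propanal (quinone keto aldehyde) | C=C(C)[C@@H]1CC(=O)C2=C(C(=O)C(OC)=C(C(C)C)C2=O)[C@@]1(C)CCC=O
A1 | alternative 1 | tert-butyl 3-[(1S,6S)-1-methyl-2-oxo-6-(prop-1-en-2-yl)cyclohexyl]propanoate (identical with 5) | C=C(C)[C@@H]1CCCC(=O)[C@@]1(C)CCC(=O)OC(C)(C)C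
A2 | alternative 2 | 7,9-dimethoxy-5-methyl-2-oxo-8-(propan-2-yl)-2,3,4,5-tetrahydro-1-benzoxepine-6-carbaldehyde (ortho-formyl aryl lactone; the benzylic centre is erased in the photoenol) | O=Cc1c(OC)c(C(C)C)c(OC)c2OC(=O)CCC(C)c12
A3 | alternative 2 | prop-2-en-1-yl (2E)-4-methylpenta-2,4-dienoate | C=C(C)/C=C/C(=O)OCC=C
A4 | alternative 2 | ring B cycloadduct: C7 hydroxyl, C6 allyl ester, C12 and C14 methyl ethers, C11–O to C3 seven-membered lactone, C5 isopropenyl, C10 methyl | C=C(C)[C@@H]1[C@@H](C(=O)OCC=C)[C@@H](O)c2c(OC)c(C(C)C)c(OC)c3c2[C@@]1(C)CCC(=O)O3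
A5 | alternative 3 | 4-methoxy-5-(phenylsulfonyl)-3-(propan-2-yl)furan-2(5H)-one | COC1=C(C(C)C)C(=O)OC1S(=O)(=O)c1ccccc1
A6 | alternative 3 | methyl 3-[(1R,6S)-1-methyl-4-oxo-6-(prop-1-en-2-yl)cyclohex-2-en-1-yl]propanoate | C=C(C)[C@@H]1CC(=O)C=C[C@@]1(C)CCC(=O)OC
A7 | alternative 3 | methyl 3-[(1S,2S)-5,8-dihydroxy-7-methoxy-1-methyl-4-oxo-6-(propan-2-yl)-2-(prop-1-en-2-yl)-1,2,3,4-tetrahydronaphthalen-1-yl]propanoate | C=C(C)[C@@H]1CC(=O)c2c(O)c(C(C)C)c(OC)c(O)c2[C@@]1(C)CCC(=O)OC
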